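## Structural features

The target joins two ring systems through a single C–C bond: a 5,7,8-trimethoxy-2-phenyl-4H-chromene (pyran atoms O1', C2', C3', C4', C4a', C8a') and a trans-fused eudesmane decalin (rings A and B, C1–C10), with C4' bonded to C1. The decalin holds five stereocentres: quaternary C10 (β-methyl), C5 (α-H), C7 (β-isopropenyl), C4 (tertiary alcohol, OH α and equatorial, methyl β and 1,3-diaxial to the C10 methyl) and C1 (chromenyl group β and equatorial). The sixth stereocentre, C4', stands directly next to C1, which is itself next to C10, so the inter-ring bond is flanked by a quaternary carbon (descriptors in eudesmane numbering: 1S,4R,5R,7R,10S; chromene 4'R). Fragile groups are the enol ether C2'=C3' (hydrolysis, oxidation to a flavylium ion), the tertiary alcohol (elimination), the isopropenyl group (acid and electrophiles; hydrogenation is excluded) and the electron-rich arene, which makes any C–O bond at C4' extremely labile to acid. The real difficulty is twofold: ring A must be closed onto a ring B that already carries C5, C7 and C10, adding one extra carbon at C1 and hydrating C4 while the equally substituted C11=C12 alkene stays untouched; and C4' must be set next to this congested carbon. The key step uses the fact that the pyran ring is the [4+2] adduct of the hetero-diene O1'=C8a'–C4a'=C4', an ortho-quinone methide whose methide carbon already carries C1, with a two-carbon enol ether C2'=C3'. The chiral C1 then decides the face of C4'.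

## Logic of the disconnections

**20 to 18 (through 19).** The C2'=C3' double bond is treated as the product of an elimination, and C2' regains a silyloxy group. The enol ether is the most fragile function and is therefore made last, under weakly acidic conditions. The target becomes a saturated chroman ketal. The forward step must dehydrate the lactol without touching the C4 carbinol or the isopropenyl group.

**18 to 14 and 15 (through 16 and 17).** C3'–C4' and O1'–C2' are cut together. The pyran ring is a formal cycloadduct, so one step removes a ring, two skeletal bonds and two stereocentres, and C4' becomes a planar methide carbon attached to C1. The forward step must add 15 to one face of C4' under the control of C1 and C10, and it must do so faster than a hydrogen shift from C1.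

**14 to 13.** The aryl O–C(carbonate) bond is cut. The carbonate is the device that lets the quinone methide form under base at low temperature instead of by heat or acid. The forward step must acylate the phenol only.

**13 to 6 and 11.** The C4'–C4a' bond is cut between an aldehyde carbon and the ortho C–H of a phenol. This makes the plan convergent, and the only free ortho position of 11 fixes the regiochemistry. The forward step must be ortho-specific and free of acid-labile protecting groups, because the benzylic C–O bond of 13 ionises easily.

**6 to 5.** C2–C3 and C4–O are cut. Ring A is closed onto ring B by joining two π systems that sit on neighbouring ring carbons, and the C4 oxygen arrives in the same event. The forward step must close through C2 and not through the carbonyl carbon, take up water on the α face of C4, and spare the C7 isopropenyl group.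

**5 to 4 to 3 to 1.** The α-methylene carbon, the aldehyde oxidation level and the terminal C–O bond are removed in turn. This leads back to 1, which supplies all fifteen carbons and the stereocentres C5, C7 and C10. The forward sequence must tell a monosubstituted alkene from two 1,1-disubstituted ones.

**11 to 9 (through 10) to 8 to 7.** Three aryl C–O bonds are traced back: the phenol oxygen to a formyl group (oxygen insertion), one methoxy group to the free phenol of 7, one to the bromide. The forward order must keep the formyl group until both methoxy groups are in place.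

## Other disconnections considered

**Alternative 1:** C5–C10 and C1–C2 are cut together, so that rings A and B arise at once from the acyclic triene A1. In A1 an E-configured enoate C10=C1 is tethered by C9–C6 to a 2-methyl diene C5=C4–C3=C2, and C7 from the chiral pool is the only stereocentre. The forward key step is an intramolecular Diels–Alder reaction that would give the octalin ester A2.
- In its favour: one step makes both carbocycles, the quaternary C10 and the C1 carbon that later becomes C4'. The cis relation of the C10 methyl and the C1 substituent follows from the enoate geometry.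
- Better than the chosen plan on one point: the trisubstituted C3=C4 alkene of A2 can be told apart from the isopropenyl group by a peracid, so C4 hydration would rest on epoxidation and hydride opening. Step 4 of the chosen plan has no direct precedent.
- Against it: the dienophile is β,β-disubstituted and must create a quaternary carbon, so forcing conditions are to be expected. The trans ring fusion and the face relative to C7 depend on one transition state out of four. A1 needs a multistep linear assembly, and A2 needs about four further operations to reach 6.
- Comparison: on structure the two plans are equal, since both deliver the same decalin with the C1 carbon in place. On mechanism the pericyclic step is more predictable in bond formation and less predictable in diastereoselectivity than the cationic closure. On step economy the chosen plan is shorter, because 1 already contains ring B and three stereocentres.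

**Alternative 2:** C9–C10 and C5–C6 are cut, so ring B is annulated onto a ring A that is the epoxy ketone A3. The forward key step is the Robinson annulation of A3 with methyl vinyl ketone A4 to the epoxy octalenone A5.
- In its favour: each bond is made by textbook enolate chemistry.
- Better than the chosen plan: the C4 oxygen and methyl are present from the start as the α-epoxide, so the hydration problem does not arise.
- At least equal: the isopropenyl group on the neighbouring carbon should steer the Michael addition as well as C1 steers the cycloaddition.
- Against it: in A5 the isopropenyl group sits on C1, where the target needs a one-carbon link, so it must be degraded. The C7 isopropenyl group must then be built from the C7 ketone with β configuration, the C5=C6 alkene reduced to the trans fusion, and the epoxide opened at C3. The epoxy ketone must also survive the basic annulation.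
- Comparison: on structure the mapping is poorer, because the one stereocentre of the chiral pool ends up at a carbon that must be rebuilt. On mechanism the individual steps are safer. On step economy the alternative is clearly longer.

**Alternative 3:** C6–C7 is cut. The forward key step is a conjugate ene cyclisation of the exocyclic enone A6, activated by (CH3)2AlCl A8, to the trans-fused decalone A7.
- In its favour: a known reaction type closes ring B, sets the trans fusion at C5 and creates the isopropenyl group with its C7 configuration through one chair-like transition state. On this point it is better than the chosen plan, which relies on an untested ring closure.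
- Equal: the oxygenated one-carbon arm on C1 is in place before the union with the arene.
- Against it: A6 carries two adjacent stereocentres (C1 and quaternary C10) that no chiral-pool compound provides, so an asymmetric synthesis is needed first. The C4 ketone of A7 would be attacked by a methyl organometallic from the equatorial α face, which gives the 4β-alcohol, the wrong epimer. The detour through methylenation, epoxidation and hydride meets the problem of two 1,1-disubstituted alkenes again.
- Comparison: on mechanism the alternative is better precedented. On structure it is weaker at C4 and in absolute configuration. On step economy it is longer.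

Key step: step 10

Assumptions (remarks on the chemistry):
- Locants C1–C15 follow eudesmane numbering; primed locants belong to the chromene.
- The carbinol carbon of 12, 13, 14 and 16 may have either configuration. It is drawn without a descriptor because it becomes trigonal in 17.
- 15 is bought; it is also one step from acetophenone (TMSCl, NaI, Et3N).
- "Safe" is read as "least likely to fail".
- The configurations of all compounds were checked against the target atom by atom and are mutually consistent. Three design points were chosen on purpose: no acid-labile phenol protecting group, no regiochemical choice in the arene–aldehyde union, and no electrophilic palladium on the 1,5-diene of 1.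

Step 1
Reactants: 1 (−)-β-elemene
Product: 3 2-[(1S,2S,4R)-1-methyl-2,4-di(prop-1-en-2-yl)cyclohexyl]ethan-1-ol, via alkyl catecholboronate 2 (not isolated)
Conditions: catecholborane (1.1 equiv), RhCl(PPh3)3 (2 mol%), THF, 0 °C to rt; then NaOH, H2O2, 0 °C
Reagents that add atoms: hydrogen peroxide, OO
Why: Rhodium-catalysed hydroboration is very sensitive to alkene substitution, so the monosubstituted vinyl group should react ahead of the two 1,1-disubstituted isopropenyl groups and place boron on the terminal carbon; oxidative work-up gives the primary alcohol and no stereocentre is formed or touched.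

Step 2
Reactants: 3 2-[(1S,2S,4R)-1-methyl-2,4-di(prop-1-en-2-yl)cyclohexyl]ethan-1-ol
Product: 4 2-[(1S,2S,4R)-1-methyl-2,4-di(prop-1-en-2-yl)cyclohexyl]acetaldehyde
Conditions: TEMPO (10 mol%), PhI(OAc)2, CH2Cl2, rt
Reagents that add atoms: none
Why: Oxoammonium-mediated oxidation of a primary alcohol stops at the aldehyde and leaves the three alkenes alone.

Step 3
Reactants: 4 2-[(1S,2S,4R)-1-methyl-2,4-di(prop-1-en-2-yl)cyclohexyl]acetaldehyde
Product: 5 2-[(1R,2S,4R)-1-methyl-2,4-di(prop-1-en-2-yl)cyclohexyl]prop-2-enal (ring configuration as in 1; the descriptor at the quaternary carbon changes by priority only)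
Conditions: 37% aq. HCHO, pyrrolidine (10 mol%), EtCO2H (10 mol%), i-PrOH, 45 °C
Reagents that add atoms: formaldehyde, C=O
Why: Amine-catalysed Mannich-type α-methylenation (enamine plus formaldehyde-derived iminium ion, then elimination); the CH2 group next to the quaternary carbon is the only enolisable position, so there is no regiochemical choice.

Step 4
Reactants: 5 2-[(1R,2S,4R)-1-methyl-2,4-di(prop-1-en-2-yl)cyclohexyl]prop-2-enal
Product: 6 4α-hydroxyeudesm-11-ene-1β-carbaldehyde (trans-decalin; 10β-CH3; 5α-H; 7β-isopropenyl; 4α-OH and 4β-CH3; 1β-CHO)
Conditions: Sc(OTf)3 (10 mol%), 2,6-di-tert-butyl-4-methylpyridine (10 mol%), H2O (5 equiv), MeNO2, 0 °C to rt; then DBU (cat.), CH2Cl2, rt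
Reagents that add atoms: water, O
Why: Proposed new method: carbonyl-bound Sc(OTf)3 makes C2 of the 2-alkylpropenal electrophilic, the isopropenyl group on the neighbouring ring carbon (held gauche to it) attacks through its CH2 terminus in a chair-like 6-endo closure that forms C2–C3, and water captures the developing tertiary C4 cation anti to the new bond, that is from the equatorial α face away from the axial C10 methyl, which sets 4α-OH and 4β-CH3; the enol that results is protonated and DBU equilibrates the formyl group to the equatorial 1β position; the hindered pyridine removes adventitious strong acid so that the C7 isopropenyl group is not protonated, and capture of the cation by the enol oxygen is impossible because a bridge across ring A cannot form in a trans-decalin; the closest known reaction types are the Lewis-acid-promoted conjugate ene and Prins cyclisations of α-methylene carbonyl compounds with alkenes and the hydrative Prins cyclisation of citronellal to p-menthane-3,8-diol, and the same C4 cation is the one hydrated in acid-mediated germacrene-to-selinenol cyclisations.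

Step 5
Reactants: 7 5-bromo-2-hydroxy-3-methoxybenzaldehyde
Product: 8 2-hydroxy-3,5-dimethoxybenzaldehyde
Conditions: NaOMe (4 equiv), CuBr (10 mol%), DMF/MeOH, 110 °C; then aq. HCl
Reagents that add atoms: sodium methoxide, [Na+].[O-]C
Why: Copper-catalysed Ullmann-type methoxylation of an aryl bromide, a reaction that is routine on bromo-hydroxybenzaldehydes; the phenoxide and the formyl group are tolerated.

Step 6
Reactants: 8 2-hydroxy-3,5-dimethoxybenzaldehyde
Product: 9 2,3,5-trimethoxybenzaldehyde
Conditions: MeI, K2CO3, DMF, rt
Reagents that add atoms: iodomethane, CI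
Why: Williamson O-methylation of the only phenol.

Step 7
Reactants: 9 2,3,5-trimethoxybenzaldehyde
Product: 11 2,3,5-trimethoxyphenol, via aryl formate 10 (not isolated)
Conditions: mCPBA, CH2Cl2, 0 °C to rt; then K2CO3 (cat.), MeOH, rt
Reagents that add atoms: 3-chloroperoxybenzoic acid, O=C(OO)c1cccc(Cl)c1
Why: Baeyer–Villiger oxidation of an electron-rich benzaldehyde (Dakin-type): the aryl group with its ortho methoxy donor migrates in preference to hydrogen, and the formate is removed by methanolysis.

Step 8
Reactants: 6 4α-hydroxyeudesm-11-ene-1β-carbaldehyde; 11 2,3,5-trimethoxyphenol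
Product: 13 2-[hydroxy(4α-hydroxyeudesm-11-en-1β-yl)methyl]-3,5,6-trimethoxyphenol, via benzodioxaborin 12 (not isolated)
Conditions: PhB(OH)2 (1.2 equiv), EtCO2H (0.3 equiv), toluene, 4 Å MS, 80 °C; then 30% H2O2, THF, 0 °C to rt
Reagents that add atoms: none
Why: Boronic-acid-templated ortho-hydroxyalkylation of a phenol: phenol and aldehyde are both bound to boron, so the electrophilic attack is intramolecular and can reach only the single free ortho position (the para position is out of reach), and the cyclic boronate protects the labile benzylic C–O bond until neutral peroxide cleaves the B–C bond; the new carbinol stereocentre is not controlled and need not be.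

Step 9
Reactants: 13 2-[hydroxy(4α-hydroxyeudesm-11-en-1β-yl)methyl]-3,5,6-trimethoxyphenol
Product: 14 tert-butyl 2-[hydroxy(4α-hydroxyeudesm-11-en-1β-yl)methyl]-3,5,6-trimethoxyphenyl carbonate
Conditions: Boc2O (1.1 equiv), i-Pr2NEt, DMAP (5 mol%), CH2Cl2, −20 to 0 °C
Reagents that add atoms: di-tert-butyl dicarbonate, CC(C)(C)OC(=O)OC(=O)OC(C)(C)C
Why: The phenol is far more acidic and more accessible than the hindered secondary benzylic alcohol and the tertiary alcohol, so amine/DMAP acylation should give the aryl carbonate only; the low temperature is meant to prevent acyl migration to the benzylic oxygen.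

Step 10
Reactants: 14 tert-butyl 2-[hydroxy(4α-hydroxyeudesm-11-en-1β-yl)methyl]-3,5,6-trimethoxyphenyl carbonate; 15 1-phenyl-1-(trimethylsilyloxy)ethene
Product: 18 4-(4α-hydroxyeudesm-11-en-1β-yl)-5,7,8-trimethoxy-2-phenyl-2-(trimethylsilyloxy)chromane (C4' as in the target; silyloxy group cis to the decalin), via benzylic carbonate 16 (not isolated), via o-quinone methide 17 (not isolated)
Conditions: 15 (5 equiv), t-BuMgCl (2.2 equiv), Et2O, −78 to 0 °C; pH 7 buffer
Reagents that add atoms: none
Why: t-BuMgCl deprotonates both hydroxyl groups, the benzylic alkoxide takes the tert-butoxycarbonyl group from the neighbouring aryl oxygen through a six-membered transition state (16), and the magnesium phenoxide then expels tert-butyl carbonate in a 1,4-elimination that releases the magnesium-bound o-quinone methide 17 far below room temperature. 17 is an electron-poor 1-oxadiene (O1'=C8a'–C4a'=C4') and 15 an electron-rich enol ether, so they should combine in an inverse-electron-demand hetero-Diels–Alder reaction driven by rearomatisation; the closest known reaction type is the cycloaddition of o-quinone methides with alkyl enol ethers to 2-alkoxychromans. Bond formation is asynchronous: the CH2 terminus of 15 bonds first to the methide carbon C4' and the silyloxy-bearing carbon then closes onto O1', so the pyran ring is closed either in one suprafacial [4+2] event or, at the stepwise limit, by 6-exo-trig collapse of the phenoxide onto the silyloxocarbenium ion, and both paths give 18. C4' is controlled by C1: allylic 1,3-strain with the flanking oxygen (the 5'-methoxy group in the E isomer, the carbonyl oxygen in the Z isomer) holds the C1–H bond in the plane of the quinone methide, which places quaternary C10 with its axial methyl on one face and the C2 methylene on the other, and 15 should add anti to C10; this model leads to the required configuration for either geometry of 17. C2' follows from an endo orientation of the silyloxy group, but it is of no consequence because it becomes trigonal in step 11. The step needs addition to outrun the 1,5-hydrogen shift from C1 to the carbonyl oxygen, which would give a vinyl phenol; the low temperature, the magnesium coordination and a five-fold excess of the nucleophilic 15 are there to secure this. The tertiary C4 alkoxide is a spectator, because in a trans-decalin it cannot reach C4'.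

Step 11
Reactants: 18 4-(4α-hydroxyeudesm-11-en-1β-yl)-5,7,8-trimethoxy-2-phenyl-2-(trimethylsilyloxy)chromane
Product: 20 (4'R)-4'-[(1S,4R,5R,7R,10S)-4-hydroxyeudesm-11-en-1-yl]-5',7',8'-trimethoxy-2'-phenyl-4'H-chromene (the target), via lactol 19 (not isolated)
Conditions: TBAF, AcOH, THF, 0 °C; then PPTS (10 mol%), 4 Å MS, toluene, 50 °C
Reagents that add atoms: none
Why: Buffered fluoride removes the silyl group from the mixed ketal to give the lactol (in equilibrium with the open hydroxy ketone), and mild acid dehydrates it through the phenyl- and aryloxy-stabilised oxocarbenium ion to the conjugated enol ether; at this acidity the tertiary alcohol and the isopropenyl group should survive, and C4' is not involved.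

## Compound list

1 | (−)-β-elemene, (1S,2S,4R)-1-ethenyl-1-methyl-2,4-di(prop-1-en-2-yl)cyclohexane | C=C(C)[C@@H]1CC[C@@](C)(C=C)[C@@H](C1)C(C)=C | starting material
2 | 2-{2-[(1R,2S,4R)-1-methyl-2,4-di(prop-1-en-2-yl)cyclohexyl]ethyl}-1,3,2-benzodioxaborole | C=C(C)[C@@H]1CC[C@@](C)(CCB2Oc3ccccc3O2)[C@@H](C1)C(C)=C | intermediate (not isolated)
3 | 2-[(1S,2S,4R)-1-methyl-2,4-di(prop-1-en-2-yl)cyclohexyl]ethan-1-ol | C=C(C)[C@@H]1CC[C@@](C)(CCO)[C@@H](C1)C(C)=C | intermediate
4 | 2-[(1S,2S,4R)-1-methyl-2,4-di(prop-1-en-2-yl)cyclohexyl]acetaldehyde | C=C(C)[C@@H]1CC[C@@](C)(CC=O)[C@@H](C1)C(C)=C | intermediate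
5 | 2-[(1R,2S,4R)-1-methyl-2,4-di(prop-1-en-2-yl)cyclohexyl]prop-2-enal | C=C(C)[C@@H]1CC[C@@](C)(C(=C)C=O)[C@@H](C1)C(C)=C | intermediate
6 | 4α-hydroxyeudesm-11-ene-1β-carbaldehyde (1R,4R,5R,7R,10R; 10β-CH3, 5α-H, 7β-isopropenyl, 4α-OH, 4β-CH3, 1β-CHO) | C=C(C)[C@@H]1CC[C@]2(C)[C@@H](C1)[C@](C)(O)CC[C@H]2C=O | intermediate
7 | 5-bromo-2-hydroxy-3-methoxybenzaldehyde | COc1cc(Br)cc(C=O)c1O | starting material
8 | 2-hydroxy-3,5-dimethoxybenzaldehyde | COc1cc(OC)cc(C=O)c1O | intermediate
9 | 2,3,5-trimethoxybenzaldehyde | COc1cc(OC)cc(C=O)c1OC | intermediate
10 | 2,3,5-trimethoxyphenyl formate | COc1cc(OC)cc(OC=O)c1OC | intermediate (not isolated)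
11 | 2,3,5-trimethoxyphenol | COc1cc(OC)cc(O)c1OC | intermediate
12 | 4-(4α-hydroxyeudesm-11-en-1β-yl)-5,7,8-trimethoxy-2-phenyl-4H-1,3,2-benzodioxaborinine (either configuration at C4 of the heterocycle) | C=C(C)[C@@H]1CC[C@]2(C)[C@@H](C1)[C@](C)(O)CC[C@H]2C1OB(c2ccccc2)Oc2c(OC)c(OC)cc(OC)c21 | intermediate (not isolated)
13 | 2-[hydroxy(4α-hydroxyeudesm-11-en-1β-yl)methyl]-3,5,6-trimethoxyphenol (salicyl alcohol; either carbinol configuration) | C=C(C)[C@@H]1CC[C@]2(C)[C@@H](C1)[C@](C)(O)CC[C@H]2C(O)c1c(O)c(OC)c(OC)cc1OC | intermediate
14 | tert-butyl 2-[hydroxy(4α-hydroxyeudesm-11-en-1β-yl)methyl]-3,5,6-trimethoxyphenyl carbonate | C=C(C)[C@@H]1CC[C@]2(C)[C@@H](C1)[C@](C)(O)CC[C@H]2C(O)c1c(OC(=O)OC(C)(C)C)c(OC)c(OC)cc1OC | intermediate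
15 | 1-phenyl-1-(trimethylsilyloxy)ethene | C=C(O[Si](C)(C)C)c1ccccc1 | starting material
16 | tert-butyl (4α-hydroxyeudesm-11-en-1β-yl)(2-hydroxy-3,4,6-trimethoxyphenyl)methyl carbonate, present as its magnesium phenoxide | C=C(C)[C@@H]1CC[C@]2(C)[C@@H](C1)[C@](C)(O)CC[C@H]2C(OC(=O)OC(C)(C)C)c1c(O)c(OC)c(OC)cc1OC | intermediate (not isolated)
17 | (E)-6-[(4α-hydroxyeudesm-11-en-1β-yl)methylidene]-2,3,5-trimethoxycyclohexa-2,4-dien-1-one (o-quinone methide; the Z isomer may be present as well) | C=C(C)[C@@H]1CC[C@]2(C)[C@@H](C1)[C@](C)(O)CC[C@H]2/C=C1/C(=O)C(OC)=C(OC)C=C1OC | intermediate (not isolated)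
18 | 4-(4α-hydroxyeudesm-11-en-1β-yl)-5,7,8-trimethoxy-2-phenyl-2-(trimethylsilyloxy)chromane (C4' as in the target, silyloxy cis to the decalin) | C=C(C)[C@@H]1CC[C@]2(C)[C@@H](C1)[C@](C)(O)CC[C@H]2[C@@H]1C[C@@](O[Si](C)(C)C)(c2ccccc2)Oc2c(OC)c(OC)cc(OC)c21 | intermediate
19 | 4-(4α-hydroxyeudesm-11-en-1β-yl)-5,7,8-trimethoxy-2-phenylchroman-2-ol (lactol, either anomer, in equilibrium with the open hydroxy ketone) | C=C(C)[C@@H]1CC[C@]2(C)[C@@H](C1)[C@](C)(O)CC[C@H]2[C@@H]1CC(O)(c2ccccc2)Oc2c(OC)c(OC)cc(OC)c21 | intermediate (not isolated)
20 | (4'R)-4'-[(1S,4R,5R,7R,10S)-4-hydroxyeudesm-11-en-1-yl]-5',7',8'-trimethoxy-2'-phenyl-4'H-chromene | C=C(C)[C@@H]1CC[C@]2(C)[C@@H](C1)[C@](C)(O)CC[C@H]2[C@@H]1C=C(c2ccccc2)Oc2c(OC)c(OC)cc(OC)c21 | target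

## Step count and least certain steps

Total step count: 11 (steps 1, 7, 8 and 11 have a second stage in the same flask).
Longest linear sequence: 8 steps (1, 2, 3, 4, 8, 9, 10, 11, counted from 1). The arene branch (steps 5–7) joins at step 8.

**Step 4 (the one proposed new method).**
- What may go wrong: closure through the carbonyl carbon instead of C2, since both modes give a six-membered ring; loss of a proton from the C4 cation before water arrives; acid-induced hydration or migration of the C7 isopropenyl group; water capture on the β face.
- Why: the balance between 1,2- and 1,4-attack of an alkene on an activated enal is not settled, and the medium contains little water.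
- Fallback (known chemistry only), from 5 back to 6:
  - Copper-catalysed conjugate addition of CH2=CHMgBr (CuBr·SMe2, TMSCl, THF, −78 °C) should give 2-[1-methyl-2,4-di(prop-1-en-2-yl)cyclohexyl]pent-4-enal F1.
  - Ring-closing metathesis between the new vinyl group and the neighbouring isopropenyl group (second-generation Grubbs catalyst, RuCl2(=CHPh)(PCy3)(H2IMes), CH2Cl2, 40 °C; then DBU) closes ring A as eudesma-3,11-diene-1β-carbaldehyde F2.
  - mCPBA with NaHCO3 at −20 °C should epoxidise the trisubstituted alkene faster than the isopropenyl group and from the α face, giving 3α,4α-epoxyeudesm-11-ene-1β-carbaldehyde F3.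
  - LiAlH4 opens the epoxide at the secondary C3 and reduces the aldehyde, giving 1β-(hydroxymethyl)eudesm-11-en-4α-ol F4.
  - TEMPO/PhI(OAc)2 oxidises the primary alcohol only and returns the route to 6.

**Step 10 (key step).**
- What may go wrong: tautomerisation of 17 to a vinyl phenol by 1,5-hydrogen shift from C1 before 15 adds; weak discrimination between the two faces of C4'.
- Why: the 5'-methoxy group makes the Z geometry accessible, and in that geometry the C1–H bond points at the carbonyl oxygen.
- Fallback, from 13 back to 19, without a free quinone methide: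
  - Acetylation (Ac2O, pyridine, DMAP) gives (4α-hydroxyeudesm-11-en-1β-yl)(2-acetoxy-3,4,6-trimethoxyphenyl)methyl acetate F11.
  - Bi(OTf)3 (cat.) in CH2Cl2 at −78 °C ionises the benzylic acetate, and the cation is captured by 15 in a Mukaiyama-type SN1 alkylation under the same C1 control, giving 2-[(1S)-1-(4α-hydroxyeudesm-11-en-1β-yl)-3-oxo-3-phenylpropyl]-3,5,6-trimethoxyphenyl acetate F12.
  - K2CO3 in MeOH removes the aryl acetate, and the phenol closes onto the ketone to give 19, which is dehydrated as in the second stage of step 11.

**Step 1.**
- What may go wrong: hydroboration of one of the isopropenyl groups in competition with the vinyl group.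
- Why: the vinyl group sits on a quaternary carbon and is slowed by it.
- Fallback, from 1 back to 5:
  - Wacker oxidation (PdCl2, CuCl, O2, DMF/H2O) gives 1-[(1R,2S,4R)-1-methyl-2,4-di(prop-1-en-2-yl)cyclohexyl]ethan-1-one F5.
  - KN(SiMe3)2 and PhNTf2 give the enol triflate 1-[1-methyl-2,4-di(prop-1-en-2-yl)cyclohexyl]ethenyl trifluoromethanesulfonate F6.
  - Reductive carbonylation (Pd(OAc)2, dppp, CO, HCO2Na, DMF, 70 °C) returns the route to 5.
  - This path is kept in reserve because divalent palladium may induce cyclisation of the 1,5-diene.

**Step 8.**
- What may go wrong: slow condensation at the hindered formyl group; ionisation of 12 at 80 °C and capture by a second molecule of 11; untemplated attack at the para position.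
- Fallback, from 11 back to 13, using an aryl-metal addition:
  - SEMCl and i-Pr2NEt give 1,2,5-trimethoxy-3-{[2-(trimethylsilyl)ethoxy]methoxy}benzene F7.
  - n-BuLi/TMEDA lithiates between the acetal oxygen and the 5-methoxy group. Addition of 6 (0.45 equiv; the first equivalent of aryllithium deprotonates the C4 hydroxyl) gives (4α-hydroxyeudesm-11-en-1β-yl)(3,4,6-trimethoxy-2-{[2-(trimethylsilyl)ethoxy]methoxy}phenyl)methanol F8.
  - TBAF in DMPU at 70 °C removes the acetal under basic conditions and returns the route to 13.

**Step 9.**
- What may go wrong: migration of the carbonate to the benzylic oxygen during acylation, followed by premature elimination.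
- Fallback, from 13 back to 19:
  - TBSCl and imidazole give the phenol silyl ether {2-[(tert-butyldimethylsilyl)oxy]-3,4,6-trimethoxyphenyl}(4α-hydroxyeudesm-11-en-1β-yl)methanol F9.
  - Ac2O, Et3N and DMAP give its benzylic acetate {2-[(tert-butyldimethylsilyl)oxy]-3,4,6-trimethoxyphenyl}(4α-hydroxyeudesm-11-en-1β-yl)methyl acetate F10.
  - TBAF at −78 °C in the presence of 15 unmasks the phenoxide, which expels acetate to give 17. Capture by 15 (or by the enolate that fluoride makes from it) and work-up lead to 19.

## Further compounds

F1 | step 4 | 2-[1-methyl-2,4-di(prop-1-en-2-yl)cyclohexyl]pent-4-enal (ring configuration as in 1, either configuration at C2 of the pentenal) | C=C(C)[C@@H]1CC[C@@](C)(C(CC=C)C=O)[C@@H](C1)C(C)=C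
F2 | step 4 | eudesma-3,11-diene-1β-carbaldehyde | C=C(C)[C@@H]1CC[C@]2(C)[C@@H](C1)C(C)=CC[C@H]2C=O
F3 | step 4 | 3α,4α-epoxyeudesm-11-ene-1β-carbaldehyde | C=C(C)[C@@H]1CC[C@]2(C)[C@@H](C1)[C@]1(C)O[C@@H]1C[C@H]2C=O
F4 | step 4 | 1β-(hydroxymethyl)eudesm-11-en-4α-ol | C=C(C)[C@@H]1CC[C@]2(C)[C@@H](C1)[C@](C)(O)CC[C@H]2CO
F5 | step 1 | 1-[(1R,2S,4R)-1-methyl-2,4-di(prop-1-en-2-yl)cyclohexyl]ethan-1-one | C=C(C)[C@@H]1CC[C@@](C)(C(C)=O)[C@@H](C1)C(C)=C
F6 | step 1 | 1-[1-methyl-2,4-di(prop-1-en-2-yl)cyclohexyl]ethenyl trifluoromethanesulfonate (ring configuration as in 1) | C=C(C)[C@@H]1CC[C@@](C)(C(=C)OS(=O)(=O)C(F)(F)F)[C@@H](C1)C(C)=C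
F7 | step 8 | 1,2,5-trimethoxy-3-{[2-(trimethylsilyl)ethoxy]methoxy}benzene | COc1cc(OCOCC[Si](C)(C)C)c(OC)c(OC)c1
F8 | step 8 | (4α-hydroxyeudesm-11-en-1β-yl)(3,4,6-trimethoxy-2-{[2-(trimethylsilyl)ethoxy]methoxy}phenyl)methanol (either carbinol configuration) | C=C(C)[C@@H]1CC[C@]2(C)[C@@H](C1)[C@](C)(O)CC[C@H]2C(O)c1c(OCOCC[Si](C)(C)C)c(OC)c(OC)cc1OC
F9 | step 9 | {2-[(tert-butyldimethylsilyl)oxy]-3,4,6-trimethoxyphenyl}(4α-hydroxyeudesm-11-en-1β-yl)methanol (either carbinol configuration) | C=C(C)[C@@H]1CC[C@]2(C)[C@@H](C1)[C@](C)(O)CC[C@H]2C(O)c1c(O[Si](C)(C)C(C)(C)C)c(OC)c(OC)cc1OC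
F10 | step 9 | {2-[(tert-butyldimethylsilyl)oxy]-3,4,6-trimethoxyphenyl}(4α-hydroxyeudesm-11-en-1β-yl)methyl acetate | C=C(C)[C@@H]1CC[C@]2(C)[C@@H](C1)[C@](C)(O)CC[C@H]2C(OC(C)=O)c1c(O[Si](C)(C)C(C)(C)C)c(OC)c(OC)cc1OC
F11 | step 10 | (2-acetoxy-3,4,6-trimethoxyphenyl)(4α-hydroxyeudesm-11-en-1β-yl)methyl acetate | C=C(C)[C@@H]1CC[C@]2(C)[C@@H](C1)[C@](C)(O)CC[C@H]2C(OC(C)=O)c1c(OC(C)=O)c(OC)c(OC)cc1OC
F12 | step 10 | 2-[(1S)-1-(4α-hydroxyeudesm-11-en-1β-yl)-3-oxo-3-phenylpropyl]-3,5,6-trimethoxyphenyl acetate (benzylic carbon configured as C4' of the target) | C=C(C)[C@@H]1CC[C@]2(C)[C@@H](C1)[C@](C)(O)CC[C@H]2[C@H](CC(=O)c1ccccc1)c1c(OC(C)=O)c(OC)c(OC)cc1OC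
A1 | alternative 1 | methyl (2E,8E)-3,9-dimethyl-6-(prop-1-en-2-yl)undeca-2,8,10-trienoate (C6 configured as C7 of the target) | C=C(C)[C@@H](C/C=C(\C)C=C)CC/C(C)=C/C(=O)OC
A2 | alternative 1 | methyl eudesma-3,11-diene-1β-carboxylate | C=C(C)[C@@H]1CC[C@]2(C)[C@@H](C1)C(C)=CC[C@H]2C(=O)OC
A3 | alternative 2 | 2,3-epoxy-2,6-dimethyl-5-(prop-1-en-2-yl)cyclohexan-1-one (6-methylcarvone 2,3-epoxide; C6 either configuration) | C=C(C)[C@@H]1C[C@H]2O[C@@]2(C)C(=O)C1C
A4 | alternative 2 | methyl vinyl ketone (but-3-en-2-one) | CC(=O)C=C
A5 | alternative 2 | epoxy octalenone with quaternary C10 (3α,4α-epoxy-1β-isopropenyl-4,10-dimethyl octal-5-en-7-one) | C=C(C)[C@@H]1C[C@H]2O[C@@]2(C)C2=CC(=O)CC[C@@]12C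
A6 | alternative 3 | 3-methyl-2-methylidene-3-(4-methylpent-3-en-1-yl)-4-{[(triisopropylsilyl)oxy]methyl}cyclohexan-1-one (C1 and C10 configured as in the target) | CC(C)=CCC[C@]1(C)C(=C)C(=O)CC[C@H]1CO[Si](C(C)C)(C(C)C)C(C)C
A7 | alternative 3 | trans-fused 4-decalone with 7β-isopropenyl and 1β-{[(triisopropylsilyl)oxy]methyl} | C=C(C)[C@@H]1CC[C@]2(C)[C@@H](C1)C(=O)CC[C@H]2CO[Si](C(C)C)(C(C)C)C(C)C
A8 | alternative 3 | dimethylaluminium chloride | C[Al](C)Cl
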